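**Smaller charge.** The flask holds less solid substrate than the red run, and the red run's target climbs along a straight line from 30.0 min to 60.0 min, a zero-order stretch.

| setting | red | flask |
|---|---|---|
| solid substrate | 2.1 M | 1.5 M |
| gas | 96 mM (held) | 96 mM (held) |
| remark | run made earlier |  |
| time |  | 80 min |

red run (percent of the solid substrate charged)

| time / min | target / % | dissolved substrate / % |
|---|---|---|
| 15.0 | 7.2 | 4.0 |
| 30.0 | 17.8 | 6.3 |
| 50.0 | 34.0 | 6.1 |
| 60.0 | 41.9 | 7.1 |

(readings scatter by 1 percentage point)

- the target standing at 80 min, as a percentage of the solid substrate charged
- concentration of dissolved substrate in solution at 80 min, in percent of saturation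

- solid substrate is a solid; its amount is given per volume of the solution
- what was read earlier has a scatter of 1 percentage point, one standard deviation
- at the start none of the solid substrate is in solution
- at the start none of the gas is in solution
- dissolved substrate means what is dissolved; the solid is not counted in it

**Charge turnover.** That slope gives the red charge a lifetime of 124 min, and the line meets zero at 7.84 min. Taken at the same molar rate, the flask's charge has a lifetime of 88.9 min. Time past the lag over that lifetime gives 81.2 %, the charge turnover: the fraction of the charge that the line carries into target.

**One number?** The last red reading of dissolved substrate, scaled to the flask's charge, is 9.94 %. Added to the turnover this makes 91.1 %, less than the charge, so by this reckoning, which counts the two species read, solid remains in the flask at 80 min and the line holds. The turnover is silent on saturation. Red intake, target plus dissolved substrate, reads 0.00747 min⁻¹ of the charge up to 15.0 min and 0.00830 min⁻¹ from 30.0 min to 60.0 min, with no fall as dissolved substrate built up, so this reckoning expects the flask's solution to stay well short of saturation, without a figure.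

**Forecast.** The forecast gives 76 % and 65 %, holding that “the solution is probably close to saturation”; this reckoning differs, with a turnover above that target and a solution well short of saturation.

    solid substrate ⇌ dissolved substrate, rate k1*(cs1 - [dissolved substrate]) while solid is left; crystals form when [dissolved substrate] > cs1 (solubility = 0.940 M, k = 3.80 × 10⁻⁴ s⁻¹)
    2 dissolved substrate → side product (k = 8.50 × 10⁻⁴ M⁻¹ s⁻¹)
    dissolved substrate + reagent → target (k = 0.0220 M⁻¹ s⁻¹)
    gas ⇌ reagent, rate k4*(csat - [reagent]) (kL = 0.140 s⁻¹)
    2 reagent → self-condensation product (k = 0.0600 M⁻¹ s⁻¹)

**Result.** The flask gives 79.7 % target against a turnover of 81.2 %, with dissolved substrate at 14.9 % of saturation. The half-life of dissolved substrate by its step into target at 80.0 min is 6.0 min, short against the 80 min of the run. For a neighbour charged with 2.5 M, the turnover scales to 48.7 %, and that neighbour stands at 47.8 % target after 80 min.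

The numbers in the tables come from a simulation for an exercise; the scatter is artificial.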